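The plan cuts the pyran ring twice, at C3–C4 and at O1–C2. Because the single stereogenic carbon C3 is flanked by the ArCH2 group C4 and by the quaternary, oxygenated C2, the ring-A fragment O1–C8a–C4a–C4 can be supplied as an ortho-quinone methide and the C2–C3 unit, prenyl included, as an enolate at the carboxylic acid oxidation level. A chiral triazolylidene unites them in one operation: both bonds form, a six-membered lactone closes and C3 is fixed, starting from a racemic α-chloro aldehyde and a 2-(tosylmethyl)phenol that carries OMe and OMOM. Methyl addition then turns the lactone carbonyl into C2, and the resorcinol ring is attached last by aldol condensation.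

Key step: step 7

Assumption: the (5aR,10bS) antipode of the aminoindanol-derived triazolium salt is taken as the one that leaves open the enolate face leading to (S) at C3; the sense of induction must be confirmed on lactone 14, and the equally accessible (5aS,10bR) antipode takes its place if the sense proves opposite.

Remark: atom numbers are those of the chroman skeleton of the target (O1, C2 … C8a); MOM = methoxymethyl, prenyl = 3-methylbut-2-en-1-yl, Tol = 4-methylphenyl.

Step 1
Reactants: 1 2,4,6-trihydroxybenzaldehyde
Product: 2 2,6-dihydroxy-4-methoxybenzaldehyde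
Conditions: MeI (1.0 equiv), K2CO3 (1.0 equiv), acetone, rt
Reagents that add atoms: iodomethane, CI
Why: Williamson O-methylation: the 4-hydroxyl is the most acidic and the only one not held in a hydrogen bond to the formyl group, so one equivalent of MeI with a weak base should alkylate it in preference to the two chelated hydroxyls.

Step 2
Reactants: 2 2,6-dihydroxy-4-methoxybenzaldehyde
Product: 3 2-hydroxy-4-methoxy-6-(methoxymethoxy)benzaldehyde
Conditions: MOMCl (1.05 equiv), i-Pr2NEt, CH2Cl2, 0 °C
Reagents that add atoms: chloromethyl methyl ether, COCCl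
Why: Williamson-type etherification with a chloromethyl ether: the two hydroxyls are equivalent, and once one is capped the other is locked in the chelate to the aldehyde and reacts far more slowly, so a slight excess of reagent should stop at the mono-ether.

Step 3
Reactants: 3 2-hydroxy-4-methoxy-6-(methoxymethoxy)benzaldehyde
Product: 5 5-methoxy-3-(methoxymethoxy)-2-(tosylmethyl)phenol, via salicyl alcohol 4 (not isolated)
Conditions: NaBH4, THF–H2O, 0 °C; then TolSO2Na (1.5 equiv), AcOH, rt
Reagents that add atoms: sodium 4-methylbenzenesulfinate, Cc1ccc(cc1)S(=O)[O-].[Na+]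
Why: Borohydride reduction gives the donor-rich salicyl alcohol, which under weak acid loses water to a stabilised benzylic cation that the sulfinate captures at sulfur (sulfinate S-alkylation); acetic acid is too weak to cleave the MOM ether, and telescoping avoids isolating the labile benzylic alcohol.

Step 4
Reactants: 6 2-methylbut-3-en-2-ol; 7 triethyl orthoacetate
Product: 9 ethyl 5-methylhex-4-enoate, via ketene acetal 8 (not isolated)
Conditions: EtCO2H (cat.), 140 °C, EtOH distilled off
Reagents that add atoms: none
Why: Johnson–Claisen rearrangement: acid-catalysed exchange gives the mixed ketene acetal, whose [3,3]-sigmatropic shift moves the allyl unit to carbon and delivers the γ,δ-unsaturated ester with the trisubstituted alkene already in place.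

Step 5
Reactants: 9 ethyl 5-methylhex-4-enoate
Product: 11 5-methylhex-4-enal, via aluminium hemiacetal 10 (not isolated)
Conditions: i-Bu2AlH (1.05 equiv), CH2Cl2, −78 °C; aq. potassium sodium tartrate
Reagents that add atoms: none
Why: Partial ester reduction with i-Bu2AlH: at −78 °C the tetrahedral aluminium hemiacetal persists and releases the aldehyde only on work-up, which limits over-reduction.

Step 6
Reactants: 11 5-methylhex-4-enal
Product: 12 racemic 2-chloro-5-methylhex-4-enal
Conditions: NCS (1.05 equiv), DL-proline (10 mol %), CH2Cl2, 0 °C to rt; used fresh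
Reagents that add atoms: N-chlorosuccinimide, O=C1CCC(=O)N1Cl
Why: Enamine-catalysed α-chlorination: the proline enamine is far more nucleophilic than the trisubstituted alkene and takes chlorine from NCS, and a racemate suffices because this centre is erased in the next step.

Step 7
Reactants: 5 5-methoxy-3-(methoxymethoxy)-2-(tosylmethyl)phenol; 12 racemic 2-chloro-5-methylhex-4-enal
Product: 14 (S)-7-methoxy-5-(methoxymethoxy)-3-prenylchroman-2-one, via quinone methide 13 (not isolated)
Conditions: (5aR,10bS)-2-mesityl-5a,10b-dihydro-4H,6H-indeno[2,1-b][1,2,4]triazolo[4,3-d][1,4]oxazin-2-ium chloride (10 mol %), Cs2CO3 (2.5 equiv), 4 Å molecular sieves, toluene, 0 °C to rt; 12 (1.5 equiv) added slowly; filtered through silica at once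
Reagents that add atoms: none
Why: The free carbene adds to the formyl group of 12 and the resulting Breslow intermediate expels chloride, so both enantiomers of 12 converge on one planar Z azolium enolate, while the base strips sulfinate from the phenoxide of 5 to give quinone methide 13. The enolate carbon adds to the exocyclic CH2 of 13 (C3–C4 bond) and the phenoxide so formed is acylated by the acyl azolium (O1–C2 bond), which releases the carbene. The closest known reaction type is the carbene-catalysed formal hetero-Diels–Alder annulation of azolium enolates from α-chloro aldehydes with oxadienes, including quinone methides made in situ from 2-(sulfonylmethyl)phenols. The six-membered lactone ring closes by 6-exo-trig attack of the phenoxide oxygen on the acyl azolium carbonyl. C3 is the only new stereocentre and is controlled by the catalyst, whose fused indane wall covers one face of the enolate so that the methide approaches from the open face. Only facial selectivity at the enolate carbon is needed because the methide CH2 is not prochiral, the single free ortho phenol of 5 permits one lactone regioisomer only, and a weak heterogeneous base with prompt work-up protects the acidic C3–H from epimerisation.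

Step 8
Reactants: 14 (S)-7-methoxy-5-(methoxymethoxy)-3-prenylchroman-2-one
Product: 16 (S)-2-[2-(2-hydroxypropan-2-yl)-5-methylhex-4-en-1-yl]-5-methoxy-3-(methoxymethoxy)phenol, via methyl ketone 15 (not isolated)
Conditions: MeMgBr (3.5 equiv) premixed with anhydrous CeCl3 (3.5 equiv), THF, −78 to 0 °C; H2O
Reagents that add atoms: methylmagnesium bromide, C[Mg]Br
Why: Double methyl addition to an ester (here an aryl lactone) with an organocerium reagent: the first methyl opens the lactone to ketone 15, and the weakly basic, strongly nucleophilic cerium reagent should add the second methyl faster than it enolises the ketone towards C3, so the stereocentre is carried through unchanged.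

Step 9
Reactants: 16 (S)-2-[2-(2-hydroxypropan-2-yl)-5-methylhex-4-en-1-yl]-5-methoxy-3-(methoxymethoxy)phenol
Product: 17 (S)-7-methoxy-5-(methoxymethoxy)-2,2-dimethyl-3-prenylchroman
Conditions: ZnBr2 (anhydrous, 2 equiv), MgSO4, CH2Cl2, rt
Reagents that add atoms: none
Why: Lewis-acid cyclodehydration (intramolecular SN1 etherification): ZnBr2 ionises the tertiary carbinol and the neighbouring phenol captures the cation to close the O1–C2 bond, a closure known for phenolic tertiary alcohols that carry acid-sensitive trisubstituted alkenes; with MgSO4 as desiccant no strong protic acid should build up, so the prenyl alkene is not protonated and trapped by the tertiary hydroxyl, the thiol-free medium should spare the MOM ether, and C3 is not touched.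

Step 10
Reactants: 17 (S)-7-methoxy-5-(methoxymethoxy)-2,2-dimethyl-3-prenylchroman
Product: 20 1-[(S)-7-methoxy-5-(methoxymethoxy)-2,2-dimethyl-3-prenylchroman-6-yl]ethan-1-one, via C6 aryllithium 18 (not isolated), via lithium hemiaminal 19 (not isolated)
Conditions: n-BuLi (1.3 equiv), TMEDA, THF, −20 to 0 °C; then MeC(O)N(OMe)Me, −78 °C to rt; H2O
Reagents that add atoms: N-methoxy-N-methylacetamide, CC(=O)N(C)OC
Why: Directed ortho-metalation: C6–H lies between the strongly coordinating OMOM group and OMe, whereas C8–H is flanked only by OMe and the hindered tertiary-alkyl ring oxygen, so lithiation should occur at C6, and the Weinreb amide stops at the ketone through its stable chelated adduct.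

Step 11
Reactants: 21 2,4-dihydroxybenzaldehyde
Product: 22 2,4-bis(methoxymethoxy)benzaldehyde
Conditions: MOMCl (2.5 equiv), i-Pr2NEt, CH2Cl2, 0 °C to rt
Reagents that add atoms: chloromethyl methyl ether, COCCl
Why: Williamson-type protection of both phenols as MOM ethers, the chelated 2-hydroxyl needing the excess of reagent and the longer time.

Step 12
Reactants: 20 1-[(S)-7-methoxy-5-(methoxymethoxy)-2,2-dimethyl-3-prenylchroman-6-yl]ethan-1-one; 22 2,4-bis(methoxymethoxy)benzaldehyde
Product: 24 (S,E)-3-[2,4-bis(methoxymethoxy)phenyl]-1-[7-methoxy-5-(methoxymethoxy)-2,2-dimethyl-3-prenylchroman-6-yl]prop-2-en-1-one, via aldol adduct 23 (not isolated)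
Conditions: KOH (50% aq.), EtOH, rt, dark
Reagents that add atoms: none
Why: Claisen–Schmidt condensation: the methyl ketone enolate adds to the non-enolisable aldehyde and aldol 23 dehydrates by an E1cB pathway to the conjugated E enone under thermodynamic control, while no stereocentre is acidic under these conditions.

Step 13
Reactants: 24 (S,E)-3-[2,4-bis(methoxymethoxy)phenyl]-1-[7-methoxy-5-(methoxymethoxy)-2,2-dimethyl-3-prenylchroman-6-yl]prop-2-en-1-one
Product: 25 (S,E)-3-(2,4-dihydroxyphenyl)-1-[5-hydroxy-7-methoxy-2,2-dimethyl-3-prenylchroman-6-yl]prop-2-en-1-one (CNP0333857.2)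
Conditions: 3 M aq. HCl, MeOH, rt, dark; quenched with NaHCO3 as soon as conversion is complete
Reagents that add atoms: none
Why: Acid-catalysed acetal cleavage of the three MOM ethers, the one ortho to the ketone going fastest; dilute acid at room temperature with early quenching should leave the prenyl alkene unhydrated and keep the hydroxychalcone from closing to a flavanone or a flavylium salt.

Compound list

1 | 2,4,6-trihydroxybenzaldehyde | O=Cc1c(O)cc(O)cc1O | starting material
2 | 2,6-dihydroxy-4-methoxybenzaldehyde | COc1cc(O)c(C=O)c(O)c1 | intermediate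
3 | 2-hydroxy-4-methoxy-6-(methoxymethoxy)benzaldehyde | COCOc1cc(OC)cc(O)c1C=O | intermediate
4 | 2-(hydroxymethyl)-5-methoxy-3-(methoxymethoxy)phenol (salicyl alcohol) | COCOc1cc(OC)cc(O)c1CO | intermediate
5 | 5-methoxy-3-(methoxymethoxy)-2-[(4-methylbenzenesulfonyl)methyl]phenol | COCOc1cc(OC)cc(O)c1CS(=O)(=O)c1ccc(C)cc1 | intermediate
6 | 2-methylbut-3-en-2-ol | CC(C)(O)C=C | starting material
7 | triethyl orthoacetate | CCOC(C)(OCC)OCC | starting material
8 | 1-ethoxy-1-[(2-methylbut-3-en-2-yl)oxy]ethene (ketene acetal) | C=C(OCC)OC(C)(C)C=C | intermediate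
9 | ethyl 5-methylhex-4-enoate | CCOC(=O)CCC=C(C)C | intermediate
10 | [(1-ethoxy-5-methylhex-4-en-1-yl)oxy]bis(2-methylpropyl)alumane (aluminium hemiacetal) | CCOC(CCC=C(C)C)O[Al](CC(C)C)CC(C)C | intermediate
11 | 5-methylhex-4-enal | O=CCCC=C(C)C | intermediate
12 | racemic 2-chloro-5-methylhex-4-enal | O=CC(Cl)CC=C(C)C | intermediate
13 | 3-methoxy-5-(methoxymethoxy)-6-methylidenecyclohexa-2,4-dien-1-one (ortho-quinone methide) | C=C1C(=O)C=C(OC)C=C1OCOC | intermediate
14 | (S)-7-methoxy-5-(methoxymethoxy)-3-(3-methylbut-2-en-1-yl)chroman-2-one | COc1cc2c(c(OCOC)c1)C[C@H](CC=C(C)C)C(=O)O2 | intermediate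
15 | (S)-3-{[2-hydroxy-4-methoxy-6-(methoxymethoxy)phenyl]methyl}-6-methylhept-5-en-2-one (present as its phenoxide) | COc1cc(O)c(C[C@H](CC=C(C)C)C(C)=O)c(OCOC)c1 | intermediate
16 | (S)-2-[2-(2-hydroxypropan-2-yl)-5-methylhex-4-en-1-yl]-5-methoxy-3-(methoxymethoxy)phenol | COc1cc(O)c(C[C@H](CC=C(C)C)C(C)(C)O)c(OCOC)c1 | intermediate
17 | (S)-7-methoxy-5-(methoxymethoxy)-2,2-dimethyl-3-(3-methylbut-2-en-1-yl)chroman | COc1cc2c(c(OCOC)c1)C[C@H](CC=C(C)C)C(C)(C)O2 | intermediate
18 | 6-lithio derivative of 17 (C6 aryllithium) | COc1cc2c(c(OCOC)c1[Li])C[C@H](CC=C(C)C)C(C)(C)O2 | intermediate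
19 | lithium 1-[(S)-7-methoxy-5-(methoxymethoxy)-2,2-dimethyl-3-prenylchroman-6-yl]-1-[methoxy(methyl)amino]ethan-1-olate (lithium hemiaminal) | COc1cc2c(c(OCOC)c1C(C)(O[Li])N(C)OC)C[C@H](CC=C(C)C)C(C)(C)O2 | intermediate
20 | 1-[(S)-7-methoxy-5-(methoxymethoxy)-2,2-dimethyl-3-(3-methylbut-2-en-1-yl)chroman-6-yl]ethan-1-one | COc1cc2c(c(OCOC)c1C(C)=O)C[C@H](CC=C(C)C)C(C)(C)O2 | intermediate
21 | 2,4-dihydroxybenzaldehyde | O=Cc1ccc(O)cc1O | starting material
22 | 2,4-bis(methoxymethoxy)benzaldehyde | COCOc1ccc(C=O)c(OCOC)c1 | intermediate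
23 | 3-[2,4-bis(methoxymethoxy)phenyl]-3-hydroxy-1-[(S)-7-methoxy-5-(methoxymethoxy)-2,2-dimethyl-3-prenylchroman-6-yl]propan-1-one (aldol adduct, carbinol centre undefined) | COc1cc2c(c(OCOC)c1C(=O)CC(O)c1ccc(OCOC)cc1OCOC)C[C@H](CC=C(C)C)C(C)(C)O2 | intermediate
24 | (S,E)-3-[2,4-bis(methoxymethoxy)phenyl]-1-[7-methoxy-5-(methoxymethoxy)-2,2-dimethyl-3-(3-methylbut-2-en-1-yl)chroman-6-yl]prop-2-en-1-one | COc1cc2c(c(OCOC)c1C(=O)/C=C/c1ccc(OCOC)cc1OCOC)C[C@H](CC=C(C)C)C(C)(C)O2 | intermediate
25 | (S,E)-3-(2,4-dihydroxyphenyl)-1-[5-hydroxy-7-methoxy-2,2-dimethyl-3-(3-methylbut-2-en-1-yl)chroman-6-yl]prop-2-en-1-one | COc1cc2c(c(O)c1C(=O)/C=C/c1ccc(O)cc1O)C[C@H](CC=C(C)C)C(C)(C)O2 | target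

Total step count: 13. Longest linear sequence: 9 steps (steps 1, 2, 3, 7, 8, 9, 10, 12, 13).

Steps most likely to fail

Step 7. The indane wall may shield the enolate face incompletely, the acidic C3–H of the aryl lactone may epimerise under base or sulfinate, and the donor-rich methide may self-condense before the enolate intercepts it. The fallback sets out from 3, comes back at 14, and sets C3 by auxiliary-controlled enolate alkylation with the two carbon substituents exchanging roles. Aldehyde 3 is capped (NaH, MOMCl, THF) to 4-methoxy-2,6-bis(methoxymethoxy)benzaldehyde F1. Doebner condensation with malonic acid (pyridine, piperidine, 90 °C) gives (E)-3-[4-methoxy-2,6-bis(methoxymethoxy)phenyl]prop-2-enoic acid F2. Hydrogenation (H2, Pd/C, EtOAc) gives 3-[4-methoxy-2,6-bis(methoxymethoxy)phenyl]propanoic acid F3. Activation with pivaloyl chloride and Et3N, then lithiated (S)-4-benzyloxazolidin-2-one, gives (S)-4-benzyl-3-{3-[4-methoxy-2,6-bis(methoxymethoxy)phenyl]propanoyl}oxazolidin-2-one F4. Its sodium enolate (NaN(SiMe3)2, THF, −78 °C) should take up prenyl bromide on the face away from the benzyl group to give (S)-4-benzyl-3-[(S)-2-{[4-methoxy-2,6-bis(methoxymethoxy)phenyl]methyl}-5-methylhex-4-enoyl]oxazolidin-2-one F5. Brief dilute HCl in MeOH removes both MOM groups; either of the two now equivalent phenols lactonises onto the imide carbonyl (Et3N) with loss of the auxiliary to give (S)-5-hydroxy-7-methoxy-3-prenylchroman-2-one F6. MOMCl with i-Pr2NEt then returns lactone 14.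

Step 9. Adventitious HBr may protonate the prenyl alkene, whose cation the tertiary hydroxyl would trap as an oxane; the C2 cation may lose the C3 proton or accept a hydride from C3; and the Lewis acid may cleave the MOM ether. The fallback sets out from 14, comes back at 17, and never opens the O1–C2 bond. One equivalent of MeLi (THF, −78 °C) converts the lactone into (3S)-7-methoxy-5-(methoxymethoxy)-2-methyl-3-prenylchroman-2-ol F7. Excess AlMe3 (CH2Cl2, −78 to 0 °C) ionises this lactol to the ring oxocarbenium ion and delivers the second methyl at C2. No free tertiary alcohol, open C2 cation or protic acid then coexists with the prenyl group.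

Step 10. Lithiation may also occur at C8 (between OMe and O1) or at the benzylic C4, which would give regioisomeric ketones. The fallback sets out from 17, comes back at 20, and relies on a phenol-directed reaction that can reach only C6. The MOM ether is cleaved (dilute HCl, MeOH, rt) to (S)-7-methoxy-2,2-dimethyl-3-prenylchroman-5-ol F8. Magnesium-mediated ortho-formylation (MgCl2, Et3N, paraformaldehyde, MeCN, reflux) is specific for the position ortho to the phenoxide and should give (S)-5-hydroxy-7-methoxy-2,2-dimethyl-3-prenylchroman-6-carbaldehyde F9. MOMCl with i-Pr2NEt gives (S)-7-methoxy-5-(methoxymethoxy)-2,2-dimethyl-3-prenylchroman-6-carbaldehyde F10. MeMgBr (THF, −78 °C) gives 1-[(S)-7-methoxy-5-(methoxymethoxy)-2,2-dimethyl-3-prenylchroman-6-yl]ethan-1-ol F11. Dess–Martin periodinane (NaHCO3, CH2Cl2) then oxidises this carbinol to ketone 20.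

Further compounds

F1 | step 7 | 4-methoxy-2,6-bis(methoxymethoxy)benzaldehyde | COCOc1cc(OC)cc(OCOC)c1C=O
F2 | step 7 | (E)-3-[4-methoxy-2,6-bis(methoxymethoxy)phenyl]prop-2-enoic acid | COCOc1cc(OC)cc(OCOC)c1/C=C/C(=O)O
F3 | step 7 | 3-[4-methoxy-2,6-bis(methoxymethoxy)phenyl]propanoic acid | COCOc1cc(OC)cc(OCOC)c1CCC(=O)O
F4 | step 7 | (S)-4-benzyl-3-{3-[4-methoxy-2,6-bis(methoxymethoxy)phenyl]propanoyl}oxazolidin-2-one | COCOc1cc(OC)cc(OCOC)c1CCC(=O)N2[C@@H](Cc3ccccc3)COC2=O
F5 | step 7 | (S)-4-benzyl-3-[(S)-2-{[4-methoxy-2,6-bis(methoxymethoxy)phenyl]methyl}-5-methylhex-4-enoyl]oxazolidin-2-one | COCOc1cc(OC)cc(OCOC)c1C[C@H](CC=C(C)C)C(=O)N2[C@@H](Cc3ccccc3)COC2=O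
F6 | step 7 | (S)-5-hydroxy-7-methoxy-3-(3-methylbut-2-en-1-yl)chroman-2-one | COc1cc2c(c(O)c1)C[C@H](CC=C(C)C)C(=O)O2
F7 | step 9 | (3S)-7-methoxy-5-(methoxymethoxy)-2-methyl-3-(3-methylbut-2-en-1-yl)chroman-2-ol | COc1cc2c(c(OCOC)c1)C[C@H](CC=C(C)C)C(C)(O)O2
F8 | step 10 | (S)-7-methoxy-2,2-dimethyl-3-(3-methylbut-2-en-1-yl)chroman-5-ol | COc1cc2c(c(O)c1)C[C@H](CC=C(C)C)C(C)(C)O2
F9 | step 10 | (S)-5-hydroxy-7-methoxy-2,2-dimethyl-3-(3-methylbut-2-en-1-yl)chroman-6-carbaldehyde | COc1cc2c(c(O)c1C=O)C[C@H](CC=C(C)C)C(C)(C)O2
F10 | step 10 | (S)-7-methoxy-5-(methoxymethoxy)-2,2-dimethyl-3-(3-methylbut-2-en-1-yl)chroman-6-carbaldehyde | COc1cc2c(c(OCOC)c1C=O)C[C@H](CC=C(C)C)C(C)(C)O2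
F11 | step 10 | 1-[(S)-7-methoxy-5-(methoxymethoxy)-2,2-dimethyl-3-(3-methylbut-2-en-1-yl)chroman-6-yl]ethan-1-ol | COc1cc2c(c(OCOC)c1C(C)O)C[C@H](CC=C(C)C)C(C)(C)O2
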